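## Retrosynthetic overview

1. Target 21 ⇒ trans-decalone 13 by three late operations: Pummerer unmasking of the aldehyde from a CH2S(O)Tol group, Mitsunobu esterification with inversion at C6, and hydride reduction of the C6 ketone.
2. 13 ⇒ monocyclic enone 11 by a C4–C5 disconnection (cation–olefin closure onto the ketone enol).
3. 11 ⇒ prochiral p-quinol 7 by a C10–C1 disconnection: a desymmetrising, hydroxyl/sulfoxide-directed conjugate addition of a homoprenyl group sets C9 and C10 together.
4. 7 ⇒ quinone monoketal 3 + (R)-methyl p-tolyl sulfoxide 4; 3 ⇒ oxidative dearomatisation of 2,6-dimethylphenol 1; acid 18 ⇒ sorbaldehyde + malonic acid.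
5. Ring B is the former benzene ring and ring A is closed second. Drimane numbering is used for atom labels. The SMILES is read as H5 α, 10-Me β, 9-OH α / 9-CHO β, 6-acyloxy α (1S,4R,4aS,8aS).

Assumption: the sulfinyl group steers as in the known unsubstituted sulfinylmethyl p-quinols (an R sulfoxide sends the alkyl group to the pro-R enone, syn to OH), so the R sulfoxide is used; if the methylated quinol responds in the opposite sense, the commercially available S sulfoxide is used instead.

## Route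

Step 1
Reactants: 1 2,6-dimethylphenol
Product: 3 4,4-dimethoxy-2,6-dimethylcyclohexa-2,5-dien-1-one, via 4-methoxy-2,6-dimethylphenol 2 (not isolated)
Conditions: PhI(OAc)2 (2.2 equiv), MeOH, 0 °C → rt
Reagents that add atoms: methanol CO
Why: Oxidative dearomatisation of the phenol with PhI(OAc)2, in which methanol adds para twice (first giving 2, then its oxidised form) to give the achiral p-quinone monoketal; no stereocentre is formed.

Step 2
Reactants: 3 4,4-dimethoxy-2,6-dimethylcyclohexa-2,5-dien-1-one; 4 (R)-methyl p-tolyl sulfoxide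
Product: 7 4-hydroxy-3,5-dimethyl-4-{[(R)-4-methylbenzenesulfinyl]methyl}cyclohexa-2,5-dien-1-one, via lithiated sulfoxide 5 (not isolated), via ketal carbinol 6 (not isolated)
Conditions: 4, LiN(iPr)2, THF, −78 °C; then 3, −78 °C; aq NH4Cl; then oxalic acid (cat.), THF–H2O, rt
Reagents that add atoms: lithium diisopropylamide [Li]N(C(C)C)C(C)C; water O
Why: 1,2-Addition of the α-sulfinyl carbanion to the only carbonyl group of the quinone monoketal followed by mild acid hydrolysis of the ketal (sulfinyl p-quinol synthesis); the carbinol carbon carries two identical arms and is not yet stereogenic, and the sulfur configuration is untouched.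

Step 3
Reactants: 7 4-hydroxy-3,5-dimethyl-4-{[(R)-4-methylbenzenesulfinyl]methyl}cyclohexa-2,5-dien-1-one; 8 5-bromo-2-methylpent-2-ene
Product: 11 (4S,5S)-4-hydroxy-3,5-dimethyl-5-(4-methylpent-3-en-1-yl)-4-{[(R)-4-methylbenzenesulfinyl]methyl}cyclohex-2-en-1-one, via 4-methylpent-3-enylmagnesium bromide 9 (not isolated), via tris(4-methylpent-3-enyl)aluminium 10 (not isolated)
Conditions: 8, Mg, Et2O, reflux; AlCl3 (1/3 equiv per RMgBr), 0 °C → rt, salts filtered off, toluene; then 7 (0.25 equiv) in CH2Cl2, −78 °C → rt; aq potassium sodium tartrate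
Reagents that add atoms: magnesium [Mg]; aluminium trichloride Cl[Al](Cl)Cl
Why: Proposed new method: a desymmetrising, hydroxyl- and sulfoxide-directed conjugate addition in which R3Al 10 first forms the aluminium alkoxide of 7, the sulfinyl oxygen closes a six-membered chelate, and an alkyl group is delivered to the β-carbon of the pro-R enone arm on the face of the oxygen, so that C9 (OH α) and the quaternary C10 (chain syn to OH, methyl β) are set in one event, the intramolecular delivery paying for the vicinal fully substituted carbons; the closest known reaction type is the sulfoxide-directed addition of trialkylaluminium reagents to 4-hydroxy-4-(sulfinylmethyl)cyclohexadienones, which is documented only for unsubstituted β-carbons.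

Step 4
Reactants: 11 (4S,5S)-4-hydroxy-3,5-dimethyl-5-(4-methylpent-3-en-1-yl)-4-{[(R)-4-methylbenzenesulfinyl]methyl}cyclohex-2-en-1-one
Product: 13 (4R,4aS,8aS)-4-hydroxy-3,4a,8,8-tetramethyl-4-{[(R)-4-methylbenzenesulfinyl]methyl}-4a,5,6,7,8,8a-hexahydronaphthalen-1(4H)-one, via cis-fused C5 epimer 12 (not isolated)
Conditions: CF3SO3H (2.5 equiv), (CF3)2CHOH–CH2Cl2 (1:4), −20 °C → rt, 12 h; aq NaHCO3
Reagents that add atoms: none
Why: Cation–olefin cyclisation ended by the ketone enol (intramolecular α-tert-alkylation), in which protonation of the trisubstituted alkene gives the tertiary C4 cation that is captured by C5 of the cross-conjugated enol to close six-membered ring A (O-capture by the 9-OH is reversible, C–C bond formation is not); C5 is expected cis first (axial attack, 12) and is then equilibrated by the same acid through the enol to the trans-fused ketone with H5 α, by analogy with 4,4,10-trimethyl 7-en-6-ones, which are expected to keep the trans fusion under enolising conditions.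

Step 5
Reactants: 13 (4R,4aS,8aS)-4-hydroxy-3,4a,8,8-tetramethyl-4-{[(R)-4-methylbenzenesulfinyl]methyl}-4a,5,6,7,8,8a-hexahydronaphthalen-1(4H)-one
Product: 14 (1R,4R,4aS,8aS)-3,4a,8,8-tetramethyl-4-{[(R)-4-methylbenzenesulfinyl]methyl}-1,4,4a,5,6,7,8,8a-octahydronaphthalene-1,4-diol
Conditions: iBu2AlH (3 equiv), CH2Cl2, −78 °C; aq potassium sodium tartrate
Reagents that add atoms: none
Why: 1,2-Reduction of the enone (C8 is fully substituted, so conjugate reduction does not compete) in which hydride enters C6 from the α face because the β face is screened by the axial 10-methyl and 4β-methyl groups, giving the axial 6β alcohol.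

Step 6
Reactants: 15 (2E,4E)-hexa-2,4-dienal; 16 malonic acid
Product: 18 (2E,4E,6E)-octa-2,4,6-trienoic acid, via dienylidenemalonic acid 17 (not isolated)
Conditions: pyridine, piperidine (cat.), 90 °C
Reagents that add atoms: none
Why: Knoevenagel–Doebner condensation in which the alkylidenemalonic acid 17 loses CO2 in hot pyridine to give the E alkene, so the all-E trienoic acid is formed.

Step 7
Reactants: 14 (1R,4R,4aS,8aS)-3,4a,8,8-tetramethyl-4-{[(R)-4-methylbenzenesulfinyl]methyl}-1,4,4a,5,6,7,8,8a-octahydronaphthalene-1,4-diol; 18 (2E,4E,6E)-octa-2,4,6-trienoic acid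
Product: 19 (1S,4R,4aS,8aS)-4-hydroxy-3,4a,8,8-tetramethyl-4-{[(R)-4-methylbenzenesulfinyl]methyl}-1,4,4a,5,6,7,8,8a-octahydronaphthalen-1-yl (2E,4E,6E)-octa-2,4,6-trienoate
Conditions: PPh3, DIAD, toluene–THF, 0 °C → rt
Reagents that add atoms: none
Why: Mitsunobu esterification with inversion, in which the axial allylic 6β oxyphosphonium group is displaced by the carboxylate from the open α face (an ion-pair pathway would be captured on the same face) to give the equatorial 6α ester, while the tertiary 9-OH does not react.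

Step 8
Reactants: 19 (1S,4R,4aS,8aS)-4-hydroxy-3,4a,8,8-tetramethyl-4-{[(R)-4-methylbenzenesulfinyl]methyl}-1,4,4a,5,6,7,8,8a-octahydronaphthalen-1-yl (2E,4E,6E)-octa-2,4,6-trienoate
Product: 21 (1S,4R,4aS,8aS)-4-formyl-4-hydroxy-3,4a,8,8-tetramethyl-1,4,4a,5,6,7,8,8a-octahydronaphthalen-1-yl (2E,4E,6E)-octa-2,4,6-trienoate (CNP0223516.2), via trifluoroacetoxy sulfide 20 (not isolated)
Conditions: (CF3CO)2O, 2,4,6-collidine, MeCN, 0 °C; then aq NaHCO3, rt
Reagents that add atoms: trifluoroacetic anhydride O=C(OC(=O)C(F)(F)F)C(F)(F)F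
Why: Pummerer rearrangement of the β-hydroxy sulfoxide to the α-trifluoroacetoxy sulfide 20 and hydrolysis of this O,S-acetal to the aldehyde, with the spent auxiliary leaving as the thiol; C9 is quaternary and no stereocentre is touched.

## Compound list

1 | 2,6-dimethylphenol | Cc1cccc(C)c1O | starting material
2 | 4-methoxy-2,6-dimethylphenol | COc1cc(C)c(O)c(C)c1 | intermediate (not isolated)
3 | 4,4-dimethoxy-2,6-dimethylcyclohexa-2,5-dien-1-one | COC1(OC)C=C(C)C(=O)C(C)=C1 | intermediate
4 | (R)-methyl p-tolyl sulfoxide | C[S@@](=O)c1ccc(C)cc1 | starting material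
5 | [(R)-4-methylbenzenesulfinyl]methyllithium | [Li]C[S@@](=O)c1ccc(C)cc1 | intermediate (not isolated)
6 | 4,4-dimethoxy-2,6-dimethyl-1-{[(R)-4-methylbenzenesulfinyl]methyl}cyclohexa-2,5-dien-1-ol | COC1(OC)C=C(C)C(O)(C[S@@](=O)c2ccc(C)cc2)C(C)=C1 | intermediate (not isolated)
7 | 4-hydroxy-3,5-dimethyl-4-{[(R)-4-methylbenzenesulfinyl]methyl}cyclohexa-2,5-dien-1-one | CC1=CC(=O)C=C(C)C1(O)C[S@@](=O)c1ccc(C)cc1 | intermediate
8 | 5-bromo-2-methylpent-2-ene | CC(C)=CCCBr | starting material
9 | 4-methylpent-3-enylmagnesium bromide | CC(C)=CCC[Mg]Br | intermediate (not isolated)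
10 | tris(4-methylpent-3-enyl)aluminium | CC(C)=CCC[Al](CCC=C(C)C)CCC=C(C)C | intermediate (not isolated)
11 | (4S,5S)-4-hydroxy-3,5-dimethyl-5-(4-methylpent-3-en-1-yl)-4-{[(R)-4-methylbenzenesulfinyl]methyl}cyclohex-2-en-1-one | O=C1C=C(C)[C@](O)(C[S@@](=O)c2ccc(C)cc2)[C@@](C)(CCC=C(C)C)C1 | intermediate
12 | (4R,4aS,8aR)-4-hydroxy-3,4a,8,8-tetramethyl-4-{[(R)-4-methylbenzenesulfinyl]methyl}-4a,5,6,7,8,8a-hexahydronaphthalen-1(4H)-one (cis-fused, H5 β) | O=C1C=C(C)[C@](O)(C[S@@](=O)c2ccc(C)cc2)[C@@]2(C)CCCC(C)(C)[C@@H]12 | intermediate (not isolated)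
13 | (4R,4aS,8aS)-4-hydroxy-3,4a,8,8-tetramethyl-4-{[(R)-4-methylbenzenesulfinyl]methyl}-4a,5,6,7,8,8a-hexahydronaphthalen-1(4H)-one (trans-fused, H5 α) | O=C1C=C(C)[C@](O)(C[S@@](=O)c2ccc(C)cc2)[C@@]2(C)CCCC(C)(C)[C@H]12 | intermediate
14 | (1R,4R,4aS,8aS)-3,4a,8,8-tetramethyl-4-{[(R)-4-methylbenzenesulfinyl]methyl}-1,4,4a,5,6,7,8,8a-octahydronaphthalene-1,4-diol (6β-OH, 9α-OH) | O[C@@H]1C=C(C)[C@](O)(C[S@@](=O)c2ccc(C)cc2)[C@@]2(C)CCCC(C)(C)[C@H]12 | intermediate
15 | (2E,4E)-hexa-2,4-dienal | C/C=C/C=C/C=O | starting material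
16 | malonic acid | OC(=O)CC(=O)O | starting material
17 | 2-[(2E,4E)-hexa-2,4-dien-1-ylidene]propanedioic acid | C/C=C/C=C/C=C(C(=O)O)C(=O)O | intermediate (not isolated)
18 | (2E,4E,6E)-octa-2,4,6-trienoic acid | C/C=C/C=C/C=C/C(=O)O | intermediate
19 | (1S,4R,4aS,8aS)-4-hydroxy-3,4a,8,8-tetramethyl-4-{[(R)-4-methylbenzenesulfinyl]methyl}-1,4,4a,5,6,7,8,8a-octahydronaphthalen-1-yl (2E,4E,6E)-octa-2,4,6-trienoate | C/C=C/C=C/C=C/C(=O)O[C@H]1C=C(C)[C@](O)(C[S@@](=O)c2ccc(C)cc2)[C@@]2(C)CCCC(C)(C)[C@H]12 | intermediate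
20 | (1S,4R,4aS,8aS)-4-hydroxy-3,4a,8,8-tetramethyl-4-{[(4-methylphenyl)sulfanyl](trifluoroacetoxy)methyl}-1,4,4a,5,6,7,8,8a-octahydronaphthalen-1-yl (2E,4E,6E)-octa-2,4,6-trienoate (both epimers at the O,S-acetal carbon) | C/C=C/C=C/C=C/C(=O)O[C@H]1C=C(C)[C@](O)(C(OC(=O)C(F)(F)F)Sc2ccc(C)cc2)[C@@]2(C)CCCC(C)(C)[C@H]12 | intermediate (not isolated)
21 | (1S,4R,4aS,8aS)-4-formyl-4-hydroxy-3,4a,8,8-tetramethyl-1,4,4a,5,6,7,8,8a-octahydronaphthalen-1-yl (2E,4E,6E)-octa-2,4,6-trienoate | C/C=C/C=C/C=C/C(=O)O[C@H]1C=C(C)[C@](O)(C=O)[C@@]2(C)CCCC(C)(C)[C@H]12 | target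

## Step count and risks

Total steps: 8. Longest linear sequence: 7 (steps 1, 2, 3, 4, 5, 7, 8).

**Most likely to fail, first: the desymmetrising addition (step 3).** A primary alkyl group may not be delivered to a methyl-bearing carbon next to the fully substituted C9, or methyl-free R3Al 10 may be too sluggish. The fallback sets out from 7 and comes back at 11, and swaps the sp3 nucleophile for a slim sp one followed by selective saturation.
- 3-Methylbut-2-enal is homologated with dimethyl (1-diazo-2-oxopropyl)phosphonate (K2CO3, MeOH) to 4-methylpent-3-en-1-yne F1.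
- n-BuLi and then Me2AlCl convert it into dimethyl(4-methylpent-3-en-1-yn-1-yl)aluminium F2.
- F2 transfers its alkynyl group to 7 under the same alkoxide/sulfoxide direction (alkynyl transfer from alkynyldimethylaluminium reagents is established for the parent sulfinyl quinol), giving (4R,5R)-4-hydroxy-3,5-dimethyl-5-(4-methylpent-3-en-1-yn-1-yl)-4-{[(R)-4-methylbenzenesulfinyl]methyl}cyclohex-2-en-1-one F3.
- Diimide (2-nitrobenzenesulfonyl hydrazide, Et3N, CH2Cl2) saturates only the triple bond and leaves both trisubstituted alkenes, giving 11.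

**Second: the acid-mediated ring closure and C5 equilibration (step 4).** The cation may be diverted to ethers or to attack on the enone, and the trans preference at C5 rests on analogy. The fallback sets out from 7 and comes back at 13; it builds ring A by aldol condensation and sets C5 by protonation.
- Tris[3-(2-methyl-1,3-dioxolan-2-yl)propyl]aluminium F4 (from 2-(3-chloropropyl)-2-methyl-1,3-dioxolane, Mg, then AlCl3) is added to 7 as in the main route, giving (4S,5S)-4-hydroxy-3,5-dimethyl-5-[3-(2-methyl-1,3-dioxolan-2-yl)propyl]-4-{[(R)-4-methylbenzenesulfinyl]methyl}cyclohex-2-en-1-one F5.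
- Aqueous HCl in THF frees the methyl ketone (4S,5S)-4-hydroxy-3,5-dimethyl-5-(4-oxopentyl)-4-{[(R)-4-methylbenzenesulfinyl]methyl}cyclohex-2-en-1-one F6.
- Pyrrolidine/AcOH closes ring A by intramolecular aldol condensation of C5 onto the C4 ketone, giving the cross-conjugated dienone (4R,4aS)-4-hydroxy-3,4a,8-trimethyl-4-{[(R)-4-methylbenzenesulfinyl]methyl}-4a,5,6,7-tetrahydronaphthalen-1(4H)-one F7.
- Me2CuLi/Me3SiCl (THF, −78 °C) adds the second methyl group at C4 (C8 is shielded by the neighbouring quaternary C9). Quenching the resulting enolate at −78 °C protonates C5 from the α face, opposite the 10-methyl group, and gives 13.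

**Third: the Mitsunobu inversion (step 7).** H5 α is antiperiplanar to the activated 6β oxygen, so elimination to the 5,7-diene may compete. The fallback sets out from 14 and comes back at 19, and replaces inversion by thermodynamic control.
- Al(OiPr)3, iPrOH, a little acetone, toluene, 80 °C (Meerwein–Ponndorf–Verley/Oppenauer equilibration through ketone 13) converts the strained axial alcohol into the equatorial epimer (1S,4R,4aS,8aS)-3,4a,8,8-tetramethyl-4-{[(R)-4-methylbenzenesulfinyl]methyl}-1,4,4a,5,6,7,8,8a-octahydronaphthalene-1,4-diol F8.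
- F8 is acylated with retention by 18 (N-ethyl-N′-(3-dimethylaminopropyl)carbodiimide hydrochloride, DMAP, CH2Cl2) to give 19.

Further compounds
F1 | step 3 | 4-methylpent-3-en-1-yne | C#CC=C(C)C
F2 | step 3 | dimethyl(4-methylpent-3-en-1-yn-1-yl)aluminium | C[Al](C)C#CC=C(C)C
F3 | step 3 | (4R,5R)-4-hydroxy-3,5-dimethyl-5-(4-methylpent-3-en-1-yn-1-yl)-4-{[(R)-4-methylbenzenesulfinyl]methyl}cyclohex-2-en-1-one | O=C1C=C(C)[C@](O)(C[S@@](=O)c2ccc(C)cc2)[C@@](C)(C#CC=C(C)C)C1
F4 | step 4 | tris[3-(2-methyl-1,3-dioxolan-2-yl)propyl]aluminium | CC1(CCC[Al](CCCC2(C)OCCO2)CCCC2(C)OCCO2)OCCO1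
F5 | step 4 | (4S,5S)-4-hydroxy-3,5-dimethyl-5-[3-(2-methyl-1,3-dioxolan-2-yl)propyl]-4-{[(R)-4-methylbenzenesulfinyl]methyl}cyclohex-2-en-1-one | O=C1C=C(C)[C@](O)(C[S@@](=O)c2ccc(C)cc2)[C@@](C)(CCCC2(C)OCCO2)C1
F6 | step 4 | (4S,5S)-4-hydroxy-3,5-dimethyl-5-(4-oxopentyl)-4-{[(R)-4-methylbenzenesulfinyl]methyl}cyclohex-2-en-1-one | O=C1C=C(C)[C@](O)(C[S@@](=O)c2ccc(C)cc2)[C@@](C)(CCCC(C)=O)C1
F7 | step 4 | (4R,4aS)-4-hydroxy-3,4a,8-trimethyl-4-{[(R)-4-methylbenzenesulfinyl]methyl}-4a,5,6,7-tetrahydronaphthalen-1(4H)-one | O=C1C=C(C)[C@](O)(C[S@@](=O)c2ccc(C)cc2)[C@@]2(C)CCCC(C)=C12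
F8 | step 7 | (1S,4R,4aS,8aS)-3,4a,8,8-tetramethyl-4-{[(R)-4-methylbenzenesulfinyl]methyl}-1,4,4a,5,6,7,8,8a-octahydronaphthalene-1,4-diol | O[C@H]1C=C(C)[C@](O)(C[S@@](=O)c2ccc(C)cc2)[C@@]2(C)CCCC(C)(C)[C@H]12
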